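**Retrosynthetic overview**
1. Target 23 ⇐ bis-MOM flavanone 22 by acetal cleavage.
2. The pyranone C ring of 22 ⇐ formal insertion of aryne 20 into the acyl–O bond of β-lactone (S)-9, a 4→6 ring expansion that forms O1–C8a and C4–C4a in one flask and carries C2 over unchanged.
3. Aryne 20 ⇐ aryl bromide 18 ⇐ resorcinol by MOM protection and three directed ortho-metalations (prenyl, prenyl, Br); the third A-ring oxygen arrives by cine-substitution.
4. (S)-9 ⇐ aldehyde 6 + acetyl chloride by catalytic asymmetric ketene–aldehyde [2+2]; 6 ⇐ 4-bromophenol + prenal (chromene ring), then formylation.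
5. Ring order: chromene pyran ring → β-lactone → (A ring is the resorcinol benzene) → pyranone C ring last.

Assumption: the quinidine-series catalyst in step 3 is assigned to give (S)-9 by analogy only; sign and ee are checked by chiral HPLC, and the pseudo-enantiomer O-TMS-quinine is used instead if the antipode forms.

**Step 1**
Reactants: 1 4-bromophenol; 2 3-methylbut-2-enal
Product: 4 6-bromo-2,2-dimethyl-2H-chromene, via ortho-quinone methide 3 (not isolated)
Conditions: PhB(OH)2 (1.0 equiv, recovered), EtCO2H (cat.), PhMe, reflux, Dean–Stark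
Reagents that add atoms: none
Why: Boronic-acid-templated ortho-selective condensation of the phenol with the enal loses water to give vinyl o-quinone methide 3, which closes by oxa-6π electrocyclisation to the 2,2-dimethylchromene; the para position is blocked by Br.

**Step 2**
Reactants: 4 6-bromo-2,2-dimethyl-2H-chromene
Product: 6 2,2-dimethyl-2H-chromene-6-carbaldehyde, via chromenyllithium 5 (not isolated)
Conditions: n-BuLi (1.1 equiv), THF, −78 °C; DMF, −78 → 0 °C; 1 M HCl
Reagents that add atoms: N,N-dimethylformamide, CN(C)C=O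
Why: Bromine–lithium exchange followed by Bouveault-type formylation of the aryllithium is routine and leaves the chromene alkene untouched.

**Step 3**
Reactants: 6 2,2-dimethyl-2H-chromene-6-carbaldehyde; 7 acetyl chloride
Product: 9 (4S)-4-(2,2-dimethyl-2H-chromen-6-yl)oxetan-2-one, via ketene 8 (not isolated)
Conditions: O-TMS-quinidine (10 mol%), LiClO4 (1 equiv), iPr2NEt (2.5 equiv), 7 (3 equiv, slow addition), CH2Cl2–Et2O, −78 → −40 °C
Reagents that add atoms: none
Why: Cinchona-alkaloid/Li+ co-catalysed asymmetric ketene–aldehyde [2+2] cycloaddition (Wynberg-type): the base dehydrochlorinates 7 to ketene 8, the alkaloid converts it into a chiral ammonium enolate that adds to the Si face of the Li+-activated aldehyde and lactonises, setting C4 as S.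

**Step 4**
Reactants: 10 resorcinol
Product: 11 1,3-bis(methoxymethoxy)benzene
Conditions: MOMCl (2.4 equiv), iPr2NEt (3 equiv), CH2Cl2, 0 °C → rt
Reagents that add atoms: chloromethyl methyl ether, COCCl
Why: Standard O-alkylation of both phenols installs the MOM groups that later serve as ortho-metalation directors and as the inductive regiocontrol element of the aryne.

**Step 5**
Reactants: 11 1,3-bis(methoxymethoxy)benzene; 12 1-bromo-3-methylbut-2-ene
Product: 14 1,3-bis(methoxymethoxy)-2-(3-methylbut-2-en-1-yl)benzene, via 2-lithio arene 13 (not isolated)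
Conditions: n-BuLi (1.1 equiv), THF, 0 °C → rt; CuBr·SMe2 (10 mol%), 12 (1.2 equiv), −78 → 0 °C
Reagents that add atoms: none
Why: Directed ortho-metalation takes place at the doubly activated C2–H between the two OMOM groups, and the aryl-metal is alkylated by prenyl bromide at the unhindered α-carbon (SN2).

**Step 6**
Reactants: 14 1,3-bis(methoxymethoxy)-2-(3-methylbut-2-en-1-yl)benzene; 12 1-bromo-3-methylbut-2-ene
Product: 16 1,3-bis(methoxymethoxy)-2,4-bis(3-methylbut-2-en-1-yl)benzene, via 4-lithio arene 15 (not isolated)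
Conditions: n-BuLi/TMEDA (1.2 equiv), THF, −20 → 0 °C; CuBr·SMe2 (10 mol%), 12 (1.2 equiv), −78 → 0 °C
Reagents that add atoms: none
Why: A second directed ortho-metalation occurs at C4 (C4 and C6 are equivalent), ring lithiation next to OMOM being kinetically preferred over lateral deprotonation of the prenyl CH2, and prenylation follows as in step 5.

**Step 7**
Reactants: 16 1,3-bis(methoxymethoxy)-2,4-bis(3-methylbut-2-en-1-yl)benzene
Product: 18 1-bromo-2,4-bis(methoxymethoxy)-3,5-bis(3-methylbut-2-en-1-yl)benzene, via 6-lithio arene 17 (not isolated)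
Conditions: n-BuLi/TMEDA (1.3 equiv), THF, 0 °C; BrCl2C–CCl2Br (1.4 equiv), −78 °C
Reagents that add atoms: 1,2-dibromo-1,1,2,2-tetrachloroethane, ClC(Cl)(Br)C(Cl)(Cl)Br
Why: The last OMOM-flanked ring C–H is lithiated (directed ortho-metalation) and quenched by a positive-bromine donor that, unlike NBS or Br2, does not touch the prenyl alkenes; the single remaining ring H now sits ortho to Br.

**Step 8**
Reactants: 9 (4S)-4-(2,2-dimethyl-2H-chromen-6-yl)oxetan-2-one; 18 1-bromo-2,4-bis(methoxymethoxy)-3,5-bis(3-methylbut-2-en-1-yl)benzene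
Product: 22 (2S)-2-(2,2-dimethyl-2H-chromen-6-yl)-5,7-bis(methoxymethoxy)-6,8-bis(3-methylbut-2-en-1-yl)-2,3-dihydro-4H-chromen-4-one, via lithium hydroxy-carboxylate 19 (not isolated), via aryne 20 (not isolated), via lithiated aryl ether 21 (not isolated)
Conditions: 9 (1.3 equiv), LiOH·H2O (1.3 equiv), THF–H2O, 0 °C; strip, PhMe azeotrope; then 18 (1.0 equiv), LiTMP (4 equiv, from TMPH + n-BuLi), THF–DMPU, −78 → −20 °C; inverse quench into AcOH/THF, −78 °C
Reagents that add atoms: lithium hydroxide, [Li+].[OH-] (relay: its O becomes one of the two equivalent carboxylate O atoms of 19; one of these ends as the C4 carbonyl O, the other leaves as water at the quench)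
Why: Proposed new method: hydroxide-relayed formal insertion of an aryne into the acyl–O bond of a β-lactone (4→6 ring expansion), in which HO− opens 9 at the acyl carbon with retention to give 19, LiTMP forms its alkoxide and (by ortho-deprotonation/LiBr loss from 18) aryne 20, the alkoxide adds to the aryne carbon remote from the inductively withdrawing OMOM (distortion control, i.e. the carbon next to prenyl), and the doubly O-flanked aryllithium 21 closes on the lithium carboxylate to a gem-diolate that stops at the ketone stage and returns the relay as water on quench; no bond to the stereocentre is broken, so C2 stays S; closest known chemistry is aryne C–O insertion of carboxylic acids to o-hydroxyaryl ketones and chromanones, aryne acyl-alkylation ring expansion of cyclic β-keto esters, alkoxide addition to amide-generated arynes and Parham cyclisation onto carboxylates.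

**Step 9**
Reactants: 22 (2S)-2-(2,2-dimethyl-2H-chromen-6-yl)-5,7-bis(methoxymethoxy)-6,8-bis(3-methylbut-2-en-1-yl)-2,3-dihydro-4H-chromen-4-one
Product: 23 (2S)-2-(2,2-dimethyl-2H-chromen-6-yl)-5,7-dihydroxy-6,8-bis(3-methylbut-2-en-1-yl)-2,3-dihydro-4H-chromen-4-one
Conditions: 3 M aq HCl (cat.), MeOH–THF, 40 °C
Reagents that add atoms: none
Why: Acid-catalysed acetal methanolysis removes both MOM groups under conditions routinely used for prenylated flavanones, mild enough to avoid prenyl-to-chroman cyclisation and acid- or base-mediated ring opening, so C2 is not scrambled.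

**Compound list**
1 | 4-bromophenol | Oc1ccc(Br)cc1 | starting material
2 | 3-methylbut-2-enal | CC(C)=CC=O | starting material
3 | 4-bromo-6-(3-methylbut-2-en-1-ylidene)cyclohexa-2,4-dien-1-one | O=C1C=CC(Br)=CC1=CC=C(C)C | intermediate
4 | 6-bromo-2,2-dimethyl-2H-chromene | CC1(C)C=Cc2cc(Br)ccc2O1 | intermediate
5 | (2,2-dimethyl-2H-chromen-6-yl)lithium | CC1(C)C=Cc2cc([Li])ccc2O1 | intermediate
6 | 2,2-dimethyl-2H-chromene-6-carbaldehyde | CC1(C)C=Cc2cc(C=O)ccc2O1 | intermediate
7 | acetyl chloride | CC(=O)Cl | starting material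
8 | ketene | C=C=O | intermediate
9 | (4S)-4-(2,2-dimethyl-2H-chromen-6-yl)oxetan-2-one | O=C1C[C@@H](c2ccc3c(c2)C=CC(C)(C)O3)O1 | intermediate
10 | resorcinol | Oc1cccc(O)c1 | starting material
11 | 1,3-bis(methoxymethoxy)benzene | COCOc1cccc(OCOC)c1 | intermediate
12 | 1-bromo-3-methylbut-2-ene | CC(C)=CCBr | starting material
13 | [2,6-bis(methoxymethoxy)phenyl]lithium | COCOc1cccc(OCOC)c1[Li] | intermediate
14 | 1,3-bis(methoxymethoxy)-2-(3-methylbut-2-en-1-yl)benzene | COCOc1cccc(OCOC)c1CC=C(C)C | intermediate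
15 | [2,4-bis(methoxymethoxy)-3-(3-methylbut-2-en-1-yl)phenyl]lithium | COCOc1ccc([Li])c(OCOC)c1CC=C(C)C | intermediate
16 | 1,3-bis(methoxymethoxy)-2,4-bis(3-methylbut-2-en-1-yl)benzene | COCOc1ccc(CC=C(C)C)c(OCOC)c1CC=C(C)C | intermediate
17 | [2,4-bis(methoxymethoxy)-3,5-bis(3-methylbut-2-en-1-yl)phenyl]lithium | [Li]c1cc(CC=C(C)C)c(OCOC)c(CC=C(C)C)c1OCOC | intermediate
18 | 1-bromo-2,4-bis(methoxymethoxy)-3,5-bis(3-methylbut-2-en-1-yl)benzene | Brc1cc(CC=C(C)C)c(OCOC)c(CC=C(C)C)c1OCOC | intermediate
19 | lithium (3S)-3-(2,2-dimethyl-2H-chromen-6-yl)-3-hydroxypropanoate | [Li+].[O-]C(=O)C[C@@H](c1ccc2c(c1)C=CC(C)(C)O2)O | intermediate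
20 | 3,5-bis(methoxymethoxy)-4,6-bis(3-methylbut-2-en-1-yl)benzyne (1,2-didehydrobenzene) | C1#CC(CC=C(C)C)=C(OCOC)C(CC=C(C)C)=C1OCOC | intermediate
21 | lithium (3S)-3-(2,2-dimethyl-2H-chromen-6-yl)-3-[2-lithio-3,5-bis(methoxymethoxy)-4,6-bis(3-methylbut-2-en-1-yl)phenoxy]propanoate | [Li+].[Li]c1c(OCOC)c(CC=C(C)C)c(OCOC)c(CC=C(C)C)c1O[C@@H](CC(=O)[O-])c1ccc2c(c1)C=CC(C)(C)O2 | intermediate
22 | (2S)-2-(2,2-dimethyl-2H-chromen-6-yl)-5,7-bis(methoxymethoxy)-6,8-bis(3-methylbut-2-en-1-yl)-2,3-dihydro-4H-chromen-4-one | CC(C)=CCc1c(OCOC)c(CC=C(C)C)c2c(c1OCOC)C(=O)C[C@@H](c1ccc3c(c1)C=CC(C)(C)O3)O2 | intermediate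
23 | (2S)-2-(2,2-dimethyl-2H-chromen-6-yl)-5,7-dihydroxy-6,8-bis(3-methylbut-2-en-1-yl)-2,3-dihydro-4H-chromen-4-one | CC(C)=CCc1c(O)c(CC=C(C)C)c2c(c1O)C(=O)C[C@@H](c1ccc3c(c1)C=CC(C)(C)O3)O2 | target

**Totals**
Total steps: 9. Longest linear sequence: 6 (steps 4–9 from resorcinol); the lactone branch is steps 1–3 and joins at step 8.

**Three steps most likely to fail**

Step 8 (the proposed new step). Risks: LiTMP may deprotonate a benzylic/allylic prenyl CH2 instead of the ring C–H; the lithium alkoxide may be too weak a nucleophile (TMP adduct, aryne oligomers, hydride transfer); aryllithium 21 may be protonated or may deprotonate the benzylic C–H before it closes. Fallback with known chemistry, setting out from 18 and coming back at 22: 18 is ortho-lithiated with LiTMP in the presence of B(OiPr)3 (in-situ trap, THF, −78 °C) so that the anion is borylated before LiBr loss, giving after work-up [2-bromo-3,5-bis(methoxymethoxy)-4,6-bis(3-methylbut-2-en-1-yl)phenyl]boronic acid F1, which is oxidised (H2O2, NaOH, 0 °C) to 2-bromo-3,5-bis(methoxymethoxy)-4,6-bis(3-methylbut-2-en-1-yl)phenol F2. F2 is treated with n-BuLi (2.1 equiv, THF, −78 °C; phenoxide, then Br/Li exchange) and the antipodal lactone (4R)-4-(2,2-dimethyl-2H-chromen-6-yl)oxetan-2-one F3 (from 6 and 7 as in step 3 but with O-TMS-quinine); acyl substitution opens the lactone to the ketol (3R)-3-(2,2-dimethyl-2H-chromen-6-yl)-3-hydroxy-1-[2-hydroxy-4,6-bis(methoxymethoxy)-3,5-bis(3-methylbut-2-en-1-yl)phenyl]propan-1-one F4. Intramolecular Mitsunobu etherification (PPh3, DIAD, THF, 0 °C) closes the pyranone with inversion at the carbinol carbon and gives (2S)-22. Here O1 comes from boron oxidation and the ring closes by SN2 at C2 rather than by aryne capture and acylation.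

Step 3. Risks: the electron-rich aryl aldehyde is a poor electrophile for the ammonium enolate, and the 4-(p-alkoxyaryl) β-lactone can ionise (racemise) or decarboxylate. Fallback, setting out from 6 and coming back at 19: methyl acetate is converted (LDA, TBSCl, THF, −78 °C) into its silyl ketene acetal tert-butyl[(1-methoxyethenyl)oxy]dimethylsilane F5; a Lewis-base-activated Mukaiyama aldol addition to 6 (SiCl4, chiral bisphosphoramide 5 mol%, CH2Cl2, −78 °C, catalyst antipode for Si-face addition) gives methyl (3S)-3-(2,2-dimethyl-2H-chromen-6-yl)-3-hydroxypropanoate F6; saponification (LiOH, THF–H2O, 0 °C) gives lithium salt 19, which enters the second stage of step 8 directly, so the lactone is bypassed.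

Step 1. Risks: 4-bromophenol is a deactivated phenol for the ortho-condensation, so low conversion or 2:1 adducts are possible. Fallback, setting out from 1 and coming back at 4: O-alkylation of 1 with 3-chloro-3-methylbut-1-yne (K2CO3, KI, CuI cat., acetone, reflux) gives 1-bromo-4-[(2-methylbut-3-yn-2-yl)oxy]benzene F7, which on heating (PhNEt2, 190 °C) undergoes propargyl Claisen rearrangement, 1,5-H shift and oxa-6π closure to 4.

**Further compounds**
F1 | step 8 | [2-bromo-3,5-bis(methoxymethoxy)-4,6-bis(3-methylbut-2-en-1-yl)phenyl]boronic acid | OB(O)c1c(Br)c(OCOC)c(CC=C(C)C)c(OCOC)c1CC=C(C)C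
F2 | step 8 | 2-bromo-3,5-bis(methoxymethoxy)-4,6-bis(3-methylbut-2-en-1-yl)phenol | Oc1c(Br)c(OCOC)c(CC=C(C)C)c(OCOC)c1CC=C(C)C
F3 | step 8 | (4R)-4-(2,2-dimethyl-2H-chromen-6-yl)oxetan-2-one | O=C1C[C@H](c2ccc3c(c2)C=CC(C)(C)O3)O1
F4 | step 8 | (3R)-3-(2,2-dimethyl-2H-chromen-6-yl)-3-hydroxy-1-[2-hydroxy-4,6-bis(methoxymethoxy)-3,5-bis(3-methylbut-2-en-1-yl)phenyl]propan-1-one | O=C(C[C@@H](O)c1ccc2c(c1)C=CC(C)(C)O2)c1c(O)c(CC=C(C)C)c(OCOC)c(CC=C(C)C)c1OCOC
F5 | step 3 | tert-butyl[(1-methoxyethenyl)oxy]dimethylsilane | C=C(OC)O[Si](C)(C)C(C)(C)C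
F6 | step 3 | methyl (3S)-3-(2,2-dimethyl-2H-chromen-6-yl)-3-hydroxypropanoate | COC(=O)C[C@@H](c1ccc2c(c1)C=CC(C)(C)O2)O
F7 | step 1 | 1-bromo-4-[(2-methylbut-3-yn-2-yl)oxy]benzene | CC(C)(C#C)Oc1ccc(Br)cc1
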